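## Retrosynthetic overview

1. The target comes from its C7/C8 acetonide; ring B (the pyran) is closed last, by addition of the C1 hydroxyl to a C3 ketone and loss of water.
2. Key C3–C4 bond: an intermolecular vinylogous Mukaiyama aldol between a ring A silyl dienol ether (C4 as exocyclic CH2) and the side-chain dienal (2E,4E,6S)-4,6-dimethylocta-2,4-dienal.
3. The chloro enone with its C4 methyl comes from MeLi addition to a 5-chloro vinylogous ester (Stork–Danheiser). The C8a quaternary centre comes from two further aldols (acetaldehyde, then formaldehyde anti to the acetonide).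
4. Ring A is taken from the chiral pool: (R)-carvone, Criegee degradation, OsO4 cis-diol (C7, C8), then a regiodefined vinylogous ester (C4a=O, C6–OCH2OCH3).
5. The dienal comes from (S)-2-methylbutan-1-ol by two E-selective Wittig olefinations. Ring order: ring A (from carvone) first, ring B last.

Convention: ring carbons of all intermediates carry the target locants (C1, C3, C4, C4a, C5–C8, C8a). Face α is the face of the C7/C8 oxygens and of the acetyl group in the target; face β is the face of the C7 methyl and of C1.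

## Route

Step 1
Reactants: 1 (R)-(−)-carvone
Product: 4 (1R)-4-methyl-5-oxocyclohex-3-en-1-yl acetate, via methoxy hydroperoxide 2 (not isolated), via peracetate 3 (not isolated)
Conditions: O3, CH2Cl2/MeOH, −78 °C; then Ac2O, Et3N, DMAP (cat.), −78 °C → rt
Reagents that add atoms: ozone O=[O+][O-]; methanol CO
Why: Ozonolysis cleaves only the electron-rich isopropenyl alkene and methanol traps the carbonyl oxide; acetylation of the hydroperoxide triggers the Criegee rearrangement, in which the ring carbon migrates to oxygen with retention, so C4a keeps the carvone configuration.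

Step 2
Reactants: 4 (1R)-4-methyl-5-oxocyclohex-3-en-1-yl acetate
Product: 5 (5R)-5-hydroxy-2-methylcyclohex-2-en-1-one
Conditions: K2CO3 (0.2 equiv), MeOH, 0 °C
Reagents that add atoms: none
Why: Base-catalysed transesterification removes the acetate; it is run cold and short so that β-elimination toward 2-methylphenol does not compete, and no stereocentre is touched.

Step 3
Reactants: 5 (5R)-5-hydroxy-2-methylcyclohex-2-en-1-one
Product: 6 (5R)-5-[(tert-butyldimethylsilyl)oxy]-2-methylcyclohex-2-en-1-one
Conditions: TBSCl, imidazole, DMF, rt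
Reagents that add atoms: tert-butyldimethylsilyl chloride CC(C)(C)[Si](C)(C)Cl
Why: Imidazole-promoted silylation gives a base-stable, bulky C4a ether that later steers the osmylation.

Step 4
Reactants: 6 (5R)-5-[(tert-butyldimethylsilyl)oxy]-2-methylcyclohex-2-en-1-one
Product: 7 (2R,3R,5R)-5-[(tert-butyldimethylsilyl)oxy]-2,3-dihydroxy-2-methylcyclohexan-1-one
Conditions: OsO4 (2 mol %), NMO, citric acid, t-BuOH/H2O, rt
Reagents that add atoms: N-methylmorpholine N-oxide C[N+]1([O-])CCOCC1; water O
Why: Upjohn syn-dihydroxylation delivers both oxygens to the enone face opposite the C4a silyloxy group, which sets C7 (R) and C8 (R) as a cis-diol; the minor syn isomer is removed by chromatography.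

Step 5
Reactants: 7 (2R,3R,5R)-5-[(tert-butyldimethylsilyl)oxy]-2,3-dihydroxy-2-methylcyclohexan-1-one
Product: 8 ketone acetonide (3aR,6R,7aR)-6-[(tert-butyldimethylsilyl)oxy]-2,2,3a-trimethylhexahydro-4H-1,3-benzodioxol-4-one
Conditions: Me2C(OMe)2, camphorsulfonic acid (cat.), acetone, rt
Reagents that add atoms: 2,2-dimethoxypropane COC(C)(C)OC
Why: Acid-catalysed transketalization closes the cis-fused dioxolane on the cis-diol, which protects both hydroxyls and creates the concave/convex bias used in step 11.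

Step 6
Reactants: 8 ketone acetonide
Product: 9 methoxymethyl enol ether (C5=C6–OCH2OCH3; C4a β-OTBS)
Conditions: KN(SiMe3)2, THF/DMPU, −78 °C; MOMCl, −78 °C
Reagents that add atoms: chloromethyl methyl ether COCCl
Why: The ketone can enolize only toward C5 (C7 is quaternary) and the potassium enolate is alkylated on oxygen by the hard chloromethyl ether, which fixes the enol ether oxygen at C6.

Step 7
Reactants: 9 methoxymethyl enol ether
Product: 10 allylic alcohol (C4a β-OH; C5=C6–OCH2OCH3)
Conditions: Bu4NF, THF, 0 °C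
Reagents that add atoms: none
Why: Fluoride-mediated desilylation frees the C4a hydroxyl under basic conditions that leave the enol ether and acetonide intact.

Step 8
Reactants: 10 allylic alcohol
Product: 11 vinylogous ester (C4a=O; C5=C6–OCH2OCH3; C8a H2)
Conditions: Dess–Martin periodinane, pyridine, CH2Cl2, 0 °C → rt
Reagents that add atoms: none
Why: Dess–Martin oxidation of the allylic alcohol gives the vinylogous ester with the carbonyl unambiguously at C4a and the alkoxy group at C6.

Step 9
Reactants: 11 vinylogous ester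
Product: 12 C8a-(1-hydroxyethyl) vinylogous ester (diastereomer mixture)
Conditions: LiN(iPr)2, THF, −78 °C; CH3CHO, −78 °C
Reagents that add atoms: acetaldehyde CC=O
Why: Kinetic deprotonation of a vinylogous ester occurs at the α′ carbon (C8a), and the lithium enolate undergoes a fast aldol addition at −78 °C before β-elimination of the C8 oxygen can compete; both new stereocentres are erased in steps 10 and 11.

Step 10
Reactants: 12 C8a-(1-hydroxyethyl) vinylogous ester
Product: 13 C8a-acetyl vinylogous ester (enolized β-diketone)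
Conditions: Dess–Martin periodinane, pyridine, CH2Cl2, rt
Reagents that add atoms: none
Why: Dess–Martin oxidation of the β-hydroxy ketone gives the β-diketone, which makes C8a acidic enough for a mild second C–C bond formation.

Step 11
Reactants: 13 C8a-acetyl vinylogous ester
Product: 14 C8a β-hydroxymethyl α-acetyl vinylogous ester
Conditions: 37% aq. CH2O, KHCO3 (cat.), THF, 0 °C
Reagents that add atoms: formaldehyde C=O
Why: Aldol (Tollens-type) hydroxymethylation of the enolized β-diketone: formaldehyde attacks C8a from the convex β face, opposite the cis-fused dioxolane on C8, which sets the quaternary centre with CH2OH trans and acetyl cis to the C8 oxygen.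

Step 12
Reactants: 14 C8a β-hydroxymethyl α-acetyl vinylogous ester
Product: 15 tert-butyldiphenylsilyl ether of 14
Conditions: TBDPSCl, imidazole, CH2Cl2, 0 °C → rt
Reagents that add atoms: tert-butyldiphenylsilyl chloride CC(C)(C)[Si](Cl)(c1ccccc1)c1ccccc1
Why: Silylation of the primary alcohol blocks retro-aldol loss of formaldehyde and reserves this oxygen for the ring B closure.

Step 13
Reactants: 15 tert-butyldiphenylsilyl ether of 14
Product: 16 C8a α-(1-hydroxyethyl) compound (carbinol epimers)
Conditions: NaBH4, MeOH/CH2Cl2, −78 → −40 °C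
Reagents that add atoms: none
Why: Chemoselective hydride reduction of the saturated methyl ketone (the vinylogous ester carbonyl is far less electrophilic) masks the acetyl group; the carbinol configuration is irrelevant because it is reoxidized in step 25.

Step 14
Reactants: 16 C8a α-(1-hydroxyethyl) compound
Product: 17 triethylsilyl ether of 16
Conditions: Et3SiOTf, 2,6-lutidine, CH2Cl2, −78 °C
Reagents that add atoms: triethylsilyl triflate CC[Si](CC)(CC)OS(=O)(=O)C(F)(F)F
Why: Silylation of the hindered secondary alcohol prevents retro-aldol fragmentation of a β-alkoxide during the organolithium addition in step 16.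

Step 15
Reactants: 17 triethylsilyl ether of 16
Product: 18 5-chloro vinylogous ester
Conditions: N-chlorosuccinimide, DMF, 0 °C → rt
Reagents that add atoms: N-chlorosuccinimide O=C1CCC(=O)N1Cl
Why: Electrophilic chlorination occurs at C5, the nucleophilic α carbon of the vinylogous ester and the only activated sp2 C–H in the molecule.

Step 16
Reactants: 18 5-chloro vinylogous ester
Product: 20 2-chloro-3-methyl enone (C6=O; C5–Cl; C4a–CH3; free C8a carbinol arm), via tertiary carbinol adduct 19 (not isolated)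
Conditions: MeLi, THF, −78 °C; then 1 M HCl, THF, 0 °C → rt
Reagents that add atoms: methyllithium [Li]C
Why: Stork–Danheiser transposition: MeLi adds 1,2 to the non-enolizable C4a carbonyl, and acid ionizes the tertiary allylic carbinol and hydrolyses the enol ether to the transposed enone, the acid also cleaving the triethylsilyl ether.

Step 17
Reactants: 20 2-chloro-3-methyl enone
Product: 21 bis(triethylsilyl) dienol ether (C6–OSiEt3; C5–Cl; C4a=CH2; arm OSiEt3)
Conditions: Et3SiOTf (2.5 equiv), Et3N, CH2Cl2, −78 → 0 °C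
Reagents that add atoms: triethylsilyl triflate CC[Si](CC)(CC)OS(=O)(=O)C(F)(F)F
Why: Soft enolization (O-silylation, then γ-deprotonation by the amine) can only remove a C4 methyl proton because C7 and C8a are quaternary, so a single silyl dienol ether forms while the free carbinol is silylated at the same time.

Step 18
Reactants: 22 (S)-2-methylbutan-1-ol
Product: 24 ethyl (2E,4S)-2,4-dimethylhex-2-enoate, via (S)-2-methylbutanal 23 (not isolated)
Conditions: TEMPO (cat.), PhI(OAc)2, CH2Cl2, rt; then Ph3P=C(CH3)CO2Et, rt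
Reagents that add atoms: ethyl 2-(triphenylphosphoranylidene)propanoate CCOC(=O)C(C)=P(c1ccccc1)(c1ccccc1)c1ccccc1
Why: TEMPO/PhI(OAc)2 oxidation gives the configurationally labile aldehyde, which is trapped in the same flask by a stabilized ylide (Wittig reaction) to give the E trisubstituted enoate without loss of the S centre.

Step 19
Reactants: 24 ethyl (2E,4S)-2,4-dimethylhex-2-enoate
Product: 25 (2E,4S)-2,4-dimethylhex-2-en-1-ol
Conditions: iBu2AlH (2.2 equiv), CH2Cl2, −78 °C
Reagents that add atoms: none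
Why: iBu2AlH reduces the conjugated ester 1,2 to the allylic alcohol without touching the alkene or the stereocentre.

Step 20
Reactants: 25 (2E,4S)-2,4-dimethylhex-2-en-1-ol
Product: 26 (2E,4S)-2,4-dimethylhex-2-enal
Conditions: MnO2, CH2Cl2, rt
Reagents that add atoms: none
Why: MnO2 selectively oxidizes the allylic alcohol to the enal under neutral conditions with retention of the E geometry.

Step 21
Reactants: 26 (2E,4S)-2,4-dimethylhex-2-enal
Product: 27 (2E,4E,6S)-N-methoxy-N,4,6-trimethylocta-2,4-dienamide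
Conditions: Ph3P=CHC(O)N(OMe)Me, toluene, 80 °C
Reagents that add atoms: N-methoxy-N-methyl-2-(triphenylphosphoranylidene)acetamide CON(C)C(=O)C=P(c1ccccc1)(c1ccccc1)c1ccccc1
Why: Wittig olefination with a stabilized amide ylide gives the new disubstituted alkene with E geometry under neutral conditions.

Step 22
Reactants: 27 (2E,4E,6S)-N-methoxy-N,4,6-trimethylocta-2,4-dienamide
Product: 28 (2E,4E,6S)-4,6-dimethylocta-2,4-dienal
Conditions: iBu2AlH, THF, −78 °C
Reagents that add atoms: none
Why: Reduction of the Weinreb amide stops at the chelated tetrahedral intermediate, which releases the dienal on work-up without over-reduction.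

Step 23
Reactants: 21 bis(triethylsilyl) dienol ether; 28 (2E,4E,6S)-4,6-dimethylocta-2,4-dienal
Product: 29 vinylogous aldol adduct (C4 H2–C3 H(OH)–dienyl on C4a; C3 epimers)
Conditions: BF3·OEt2, CH2Cl2, −78 °C
Reagents that add atoms: none
Why: Vinylogous Mukaiyama aldol: the BF3-activated dienal is attacked 1,2 by the exocyclic CH2 terminus (γ carbon) of the silyl dienol ether, the α carbon being blocked by chlorine, which forms the C3–C4 bond; the new carbinol centre is oxidized away in step 25.

Step 24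
Reactants: 29 vinylogous aldol adduct
Product: 30 diol (C3–OH and C8a 1-hydroxyethyl arm; C1–OTBDPS kept)
Conditions: HF·pyridine, pyridine, THF, 0 °C
Reagents that add atoms: none
Why: Buffered fluoride cleaves the labile triethylsilyl ether selectively while the tert-butyldiphenylsilyl ether and the acetonide survive.

Step 25
Reactants: 30 diol
Product: 31 seco diketone (C3 dienone; C8a acetyl)
Conditions: Dess–Martin periodinane (2.5 equiv), pyridine, CH2Cl2, 0 °C → rt
Reagents that add atoms: none
Why: Dess–Martin oxidation converts both secondary carbinols at once, giving the C3 ketone and unveiling the C8a acetyl group.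

Step 26
Reactants: 31 seco diketone
Product: 34 acetonide of the target, via free C1 alcohol 32 (not isolated), via C3 hemiketal 33 (not isolated)
Conditions: HF·pyridine, THF, rt
Reagents that add atoms: none
Why: Acidic fluoride removes the tert-butyldiphenylsilyl group without forming a retro-aldol-prone alkoxide; the C1 hydroxyl then adds to the C3 ketone (six-membered hemiketal) and dehydration gives the conjugated cyclic dienol ether of ring B.

Step 27
Reactants: 34 acetonide of the target
Product: 35 target CNP0307047.1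
Conditions: CF3CO2H/H2O/THF, 0 °C → rt
Reagents that add atoms: none
Why: Acid hydrolysis of the acetonide frees the cis-diol without touching a stereocentre; the C8 carbinol cannot eliminate because both neighbours (C7, C8a) are quaternary, and the vinylogous ester chromophore tolerates acid.

## Compound list

1 | (R)-(−)-carvone, (5R)-2-methyl-5-(prop-1-en-2-yl)cyclohex-2-en-1-one | O=C1C(C)=CC[C@@H](C(C)=C)C1 | starting material
2 | methoxy hydroperoxide, (5R)-5-(1-hydroperoxy-1-methoxyethyl)-2-methylcyclohex-2-en-1-one (epimers at the peroxy carbon) | O=C1C(C)=CC[C@@H](C(C)(OC)OO)C1 | intermediate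
3 | peracetate of 2 | O=C1C(C)=CC[C@@H](C(C)(OC)OOC(C)=O)C1 | intermediate
4 | (1R)-4-methyl-5-oxocyclohex-3-en-1-yl acetate | O=C1C(C)=CC[C@@H](OC(C)=O)C1 | intermediate
5 | (5R)-5-hydroxy-2-methylcyclohex-2-en-1-one | O=C1C(C)=CC[C@@H](O)C1 | intermediate
6 | (5R)-5-[(tert-butyldimethylsilyl)oxy]-2-methylcyclohex-2-en-1-one | O=C1C(C)=CC[C@@H](O[Si](C)(C)C(C)(C)C)C1 | intermediate
7 | (2R,3R,5R)-5-[(tert-butyldimethylsilyl)oxy]-2,3-dihydroxy-2-methylcyclohexan-1-one (cis-diol anti to the silyloxy group) | O=C1[C@](C)(O)[C@H](O)C[C@@H](O[Si](C)(C)C(C)(C)C)C1 | intermediate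
8 | ketone acetonide, (3aR,6R,7aR)-6-[(tert-butyldimethylsilyl)oxy]-2,2,3a-trimethylhexahydro-4H-1,3-benzodioxol-4-one | O=C1[C@]2(C)OC(C)(C)O[C@@H]2C[C@@H](O[Si](C)(C)C(C)(C)C)C1 | intermediate
9 | methoxymethyl enol ether of 8 (C5=C6–OCH2OCH3; C4a β-OTBS; C7/C8 α-acetonide) | COCOC=1[C@]2(C)OC(C)(C)O[C@@H]2C[C@@H](O[Si](C)(C)C(C)(C)C)C=1 | intermediate
10 | allylic alcohol (C4a β-OH; C5=C6–OCH2OCH3) | COCOC=1[C@]2(C)OC(C)(C)O[C@@H]2C[C@@H](O)C=1 | intermediate
11 | vinylogous ester (C4a=O; C5=C6–OCH2OCH3; C7 β-CH3; C7/C8 α-acetonide; C8a H2) | COCOC=1[C@]2(C)OC(C)(C)O[C@@H]2CC(=O)C=1 | intermediate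
12 | C8a-(1-hydroxyethyl) vinylogous ester (mixture at C8a and the carbinol carbon) | COCOC=1[C@]2(C)OC(C)(C)O[C@@H]2C(C(C)O)C(=O)C=1 | intermediate
13 | C8a-acetyl vinylogous ester (β-diketone, largely enolized; C8a epimerizable) | COCOC=1[C@]2(C)OC(C)(C)O[C@@H]2C(C(C)=O)C(=O)C=1 | intermediate
14 | quaternary β-diketone, C8a with β-CH2OH and α-acetyl | COCOC=1[C@]2(C)OC(C)(C)O[C@@H]2[C@](CO)(C(C)=O)C(=O)C=1 | intermediate
15 | tert-butyldiphenylsilyl ether of 14 | COCOC=1[C@]2(C)OC(C)(C)O[C@@H]2[C@](CO[Si](c3ccccc3)(c3ccccc3)C(C)(C)C)(C(C)=O)C(=O)C=1 | intermediate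
16 | C8a α-(1-hydroxyethyl) β-(silyloxymethyl) vinylogous ester (carbinol epimers) | COCOC=1[C@]2(C)OC(C)(C)O[C@@H]2[C@](CO[Si](c3ccccc3)(c3ccccc3)C(C)(C)C)(C(C)O)C(=O)C=1 | intermediate
17 | triethylsilyl ether of 16 | COCOC=1[C@]2(C)OC(C)(C)O[C@@H]2[C@](CO[Si](c3ccccc3)(c3ccccc3)C(C)(C)C)(C(C)O[Si](CC)(CC)CC)C(=O)C=1 | intermediate
18 | 5-chloro vinylogous ester | COCOC=1[C@]2(C)OC(C)(C)O[C@@H]2[C@](CO[Si](c3ccccc3)(c3ccccc3)C(C)(C)C)(C(C)O[Si](CC)(CC)CC)C(=O)C=1Cl | intermediate
19 | tertiary carbinol adduct (C4a: OH and CH3; C4a epimers) | COCOC=1[C@]2(C)OC(C)(C)O[C@@H]2[C@](CO[Si](c3ccccc3)(c3ccccc3)C(C)(C)C)(C(C)O[Si](CC)(CC)CC)C(C)(O)C=1Cl | intermediate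
20 | 2-chloro-3-methyl enone (C6=O; C5–Cl; C4a–CH3; C8a β-CH2OTBDPS and α-CH(OH)CH3) | O=C1[C@]2(C)OC(C)(C)O[C@@H]2[C@](CO[Si](c3ccccc3)(c3ccccc3)C(C)(C)C)(C(C)O)C(C)=C1Cl | intermediate
21 | bis(triethylsilyl) dienol ether (C6–OSiEt3; C5–Cl; C4a=CH2; arm OSiEt3) | CC[Si](CC)(CC)OC=1[C@]2(C)OC(C)(C)O[C@@H]2[C@](CO[Si](c3ccccc3)(c3ccccc3)C(C)(C)C)(C(C)O[Si](CC)(CC)CC)C(=C)C=1Cl | intermediate
22 | (S)-2-methylbutan-1-ol | CC[C@H](C)CO | starting material
23 | (S)-2-methylbutanal | CC[C@H](C)C=O | intermediate
24 | ethyl (2E,4S)-2,4-dimethylhex-2-enoate | CC[C@H](C)/C=C(\C)C(=O)OCC | intermediate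
25 | (2E,4S)-2,4-dimethylhex-2-en-1-ol | CC[C@H](C)/C=C(\C)CO | intermediate
26 | (2E,4S)-2,4-dimethylhex-2-enal | CC[C@H](C)/C=C(\C)C=O | intermediate
27 | (2E,4E,6S)-N-methoxy-N,4,6-trimethylocta-2,4-dienamide | CC[C@H](C)/C=C(C)/C=C/C(=O)N(C)OC | intermediate
28 | (2E,4E,6S)-4,6-dimethylocta-2,4-dienal | CC[C@H](C)/C=C(C)/C=C/C=O | intermediate
29 | vinylogous aldol adduct (C3 carbinol epimers; arm OSiEt3; C1–OTBDPS) | O=C1[C@]2(C)OC(C)(C)O[C@@H]2[C@](CO[Si](c3ccccc3)(c3ccccc3)C(C)(C)C)(C(C)O[Si](CC)(CC)CC)C(CC(O)/C=C/C(C)=C/[C@@H](C)CC)=C1Cl | intermediate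
30 | diol (C3–OH and arm CH(OH)CH3; C1–OTBDPS) | O=C1[C@]2(C)OC(C)(C)O[C@@H]2[C@](CO[Si](c3ccccc3)(c3ccccc3)C(C)(C)C)(C(C)O)C(CC(O)/C=C/C(C)=C/[C@@H](C)CC)=C1Cl | intermediate
31 | seco diketone (C3 dienone; C8a α-acetyl; C1–OTBDPS) | O=C1[C@]2(C)OC(C)(C)O[C@@H]2[C@](CO[Si](c3ccccc3)(c3ccccc3)C(C)(C)C)(C(C)=O)C(CC(=O)/C=C/C(C)=C/[C@@H](C)CC)=C1Cl | intermediate
32 | free C1 alcohol of 31 | O=C1[C@]2(C)OC(C)(C)O[C@@H]2[C@](CO)(C(C)=O)C(CC(=O)/C=C/C(C)=C/[C@@H](C)CC)=C1Cl | intermediate
33 | C3 hemiketal (ring B closed; C3 epimers) | CC[C@H](C)/C=C(C)/C=C/C1(O)CC2=C(Cl)C(=O)[C@]3(C)OC(C)(C)O[C@@H]3[C@@]2(C(C)=O)CO1 | intermediate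
34 | 7,8-O-isopropylidene derivative (acetonide) of the target | CC[C@H](C)/C=C(C)/C=C/C1=CC2=C(Cl)C(=O)[C@]3(C)OC(C)(C)O[C@@H]3[C@@]2(C(C)=O)CO1 | intermediate
35 | (7R,8R,8aS)-8a-acetyl-5-chloro-3-[(1E,3E,5S)-3,5-dimethylhepta-1,3-dien-1-yl]-7,8-dihydroxy-7-methyl-1,7,8,8a-tetrahydro-6H-isochromen-6-one | CC[C@H](C)/C=C(C)/C=C/C1=CC2=C(Cl)C(=O)[C@](C)(O)[C@H](O)[C@@]2(C(C)=O)CO1 | target

## Step count and risk

Total step count: 27. Longest linear sequence: 22 steps (1 to 35 through steps 1–17 and 23–27); the side chain needs 5 steps (18–22).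

**Step 4 (face selectivity of the osmylation).** The 1,3-related silyloxy group may give only modest control, and everything downstream inherits this face. The fallback sets out from 6 and comes back at 7. Nucleophilic epoxidation (H2O2, LiOH, MeOH, −10 °C) proceeds by axial conjugate attack anti to the C4a substituent, as with carvone itself, and gives the α-epoxy ketone F1. CO2 insertion (CO2, LiBr, N-methylpyrrolidone, 80 °C) opens C8 with bromide and recloses with a second inversion, giving the cis-fused cyclic carbonate F2 with both oxygens on the α face. Methanolysis (K2CO3, MeOH, 0 °C) then gives 7.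

**Step 9 (lithium enolate next to the acetonide).** β-Elimination of the C8 oxygen or retro-aldol can erode the yield. The fallback sets out from 11 and comes back at 12. Soft enolization (Me3SiOTf, Et3N, CH2Cl2, 0 °C) gives the trimethylsilyl dienol ether F3 without any strongly basic enolate. A Mukaiyama aldol with acetaldehyde (BF3·OEt2, CH2Cl2, −78 °C) at the C8a terminus then gives 12.

**Step 23 (vinylogous Mukaiyama aldol).** The chloro-substituted, neopentyl dienol ether may be too unreactive, or the dienylic carbinol may ionize. The fallback sets out from 18 (and uses 28) and comes back at 34; it forms the C4–C4a bond by acetylide addition and closes ring B by oxa-Michael addition instead.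
- Dienal 28 is homologated with dimethyl (1-diazo-2-oxopropyl)phosphonate (K2CO3, MeOH) to (3E,5E,7S)-5,7-dimethylnona-3,5-dien-1-yne F4.
- Its lithium acetylide (n-BuLi, THF, −78 °C) adds to the C4a carbonyl of 18 to give the tertiary propargylic carbinol F5.
- 1 M HCl/THF converts this into the chloro ynenone with free arm carbinol F6.
- Dess–Martin oxidation gives the acetyl ynenone F7.
- HF·pyridine gives the free C1 alcohol F8.
- AuCl3 (5 mol %, CH2Cl2) promotes 6-endo-dig addition of the hydroxyl to C3 and gives 34.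

## Further compounds

F1 | step 4 | α-face C7–C8 epoxide of 6 (epoxy ketone; C4a β-OTBS) | O=C1[C@]2(C)O[C@@H]2C[C@@H](O[Si](C)(C)C(C)(C)C)C1
F2 | step 4 | cis-fused C7/C8 cyclic carbonate (both oxygens α; C4a β-OTBS) | O=C1[C@]2(C)OC(=O)O[C@@H]2C[C@@H](O[Si](C)(C)C(C)(C)C)C1
F3 | step 9 | trimethylsilyl dienol ether of 11 (C8a=C4a–OSiMe3; C5=C6–OCH2OCH3) | COCOC=1[C@]2(C)OC(C)(C)O[C@@H]2C=C(O[Si](C)(C)C)C=1
F4 | step 23 | (3E,5E,7S)-5,7-dimethylnona-3,5-dien-1-yne | CC[C@H](C)/C=C(C)/C=C/C#C
F5 | step 23 | tertiary propargylic carbinol (1,2-adduct of the acetylide of F4 at C4a of 18; C4a epimers) | COCOC=1[C@]2(C)OC(C)(C)O[C@@H]2[C@](CO[Si](c3ccccc3)(c3ccccc3)C(C)(C)C)(C(C)O[Si](CC)(CC)CC)C(O)(C#C/C=C/C(C)=C/[C@@H](C)CC)C=1Cl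
F6 | step 23 | chloro ynenone with free arm carbinol (C4a–C≡C–dienyl; C6=O) | O=C1[C@]2(C)OC(C)(C)O[C@@H]2[C@](CO[Si](c3ccccc3)(c3ccccc3)C(C)(C)C)(C(C)O)C(C#C/C=C/C(C)=C/[C@@H](C)CC)=C1Cl
F7 | step 23 | chloro ynenone with C8a acetyl | O=C1[C@]2(C)OC(C)(C)O[C@@H]2[C@](CO[Si](c3ccccc3)(c3ccccc3)C(C)(C)C)(C(C)=O)C(C#C/C=C/C(C)=C/[C@@H](C)CC)=C1Cl
F8 | step 23 | free C1 alcohol of F7 | O=C1[C@]2(C)OC(C)(C)O[C@@H]2[C@](CO)(C(C)=O)C(C#C/C=C/C(C)=C/[C@@H](C)CC)=C1Cl
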